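The lactone ring is cut from the arene at C4–C4a and C1–C8a, which turns the arene into 3,5-dimethoxybenzyne and the C4–C3–O2–C1 unit into an (R)-β-lactone. The key step is a proposed insertion of that aryne into the Cα–C(=O) bond of the β-lactone enolate: it forms both aryl–carbon bonds in one operation and expands the oxetanone to the six-membered lactone, carrying C3 over unchanged. It exploits the ortho relationship of C4a and C8a and the C8 oxygen beside C8a, which steers the enolate to C4a. The precursor is a simple 4-alkyl-β-lactone made by asymmetric ketene–aldehyde cycloaddition; cross-metathesis, hydrogenation and peri-selective demethylation finish the side chain and the phenol.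

Key step: step 2

Remark on the chemistry (assumption): hex-5-enal is taken as a commercial aldehyde, and the quinidine-derived catalyst of step 1 is assumed to give the (R)-lactone; if the sense proves opposite, the pseudo-enantiomeric quinine-derived catalyst is used instead.

Step 1
Reactants: 1 hex-5-enal; 2 acetyl chloride
Product: 4 (R)-4-(pent-4-en-1-yl)oxetan-2-one, via ketene 3 (not isolated)
Conditions: O-trimethylsilylquinidine (10 mol %), LiClO4, iPr2NEt (2.5 equiv), CH2Cl2/Et2O, −78 °C
Reagents that add atoms: none
Why: The amine converts acetyl chloride into ketene 3, whose alkaloid-bound ammonium enolate adds to the lithium-activated aldehyde and lactonises (catalytic asymmetric acyl halide–aldehyde cyclocondensation, a formal ketene–aldehyde [2+2] cycloaddition), the cinchona catalyst choosing the aldehyde face so that C4 of the lactone is expected to form as (R).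

Step 2
Reactants: 4 (R)-4-(pent-4-en-1-yl)oxetan-2-one; 5 1-bromo-3,5-dimethoxybenzene
Product: 12 (R)-6,8-dimethoxy-3-(pent-4-en-1-yl)isochroman-1-one, via lithium enolate 6 (not isolated), via ortho-lithiated bromoarene 7 (not isolated), via 3,5-dimethoxybenzyne 8 (not isolated), via aryllithium adduct 9 (not isolated), via tricyclic alkoxide 10 (not isolated), via C4-lithiated lactone 11 (not isolated)
Conditions: 4 added to LiTMP (1.1 equiv), THF, −78 °C; then 5 (1.3 equiv), LiTMP (1.5 equiv), −78 → −45 °C; AcOH, −78 °C
Reagents that add atoms: none
Why: Proposed new method: LiTMP first gives lithium enolate 6 (β-lactone enolates persist at −78 °C because ring opening by β-elimination has no orbital overlap in the flat four-membered ring) and then dehydrobrominates 5 through 7 to aryne 8; the enolate carbon adds to the aryne carbon remote from the flanking methoxy group, the aryllithium 9 so formed attacks the adjacent strained lactone carbonyl, and alkoxide 10 fragments at its former Cα–C(=O) bond to the extended enolate 11, which acetic acid protonates at C4. The closest known reaction type is the aryne σ-insertion (acyl-alkylation) into the Cα–C(=O) bond of β-ketoesters and malonates, which expands cyclic β-ketoesters by two carbons, together with the arynic condensation of simple ketone enolates through benzocyclobutenoxides; new here is an ester-type enolate without a second activating group. The six-membered lactone is not closed by direct cyclisation but arises from a 4-exo-trig carbonyl addition followed by strain-driven C–C fragmentation of the fused benzocyclobutene–oxetane, a formal two-carbon ring expansion of the oxetanone. No stereocentre is created: C3 of 12 is C4 of 4, to which no bond is made or broken, so its (R) configuration is carried over, and the transient Cα centre of 9 and 10 is lost in 11. The step needs regioselective aryne capture, secured by the methoxy group next to the aryne bond (attack at the distal carbon places the aryl anion ortho to oxygen, so that C4 ends on C4a and C1 on C8a), and insertion in preference to plain α-arylation, favoured by the absence of an acidic proton source and by the high electrophilicity of the β-lactone carbonyl; low temperature and a cold quench guard against E1cB opening of 11.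

Step 3
Reactants: 12 (R)-6,8-dimethoxy-3-(pent-4-en-1-yl)isochroman-1-one; 13 oct-1-en-3-one
Product: 15 (R)-6,8-dimethoxy-3-(6-oxoundecyl)isochroman-1-one, via enone 14 (not isolated)
Conditions: 13 (3 equiv), Hoveyda–Grubbs II catalyst (5 mol %), CH2Cl2, 40 °C; then solvent switch to EtOAc, 10% Pd/C, H2 (1 atm), rt
Reagents that add atoms: none
Why: Olefin cross-metathesis of the terminal alkene with excess electron-poor vinyl ketone should give the E-enone 14 with loss of ethene, and heterogeneous hydrogenation then saturates only the conjugated C=C bond, neither stage touching C3.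

Step 4
Reactants: 15 (R)-6,8-dimethoxy-3-(6-oxoundecyl)isochroman-1-one
Product: 16 (R)-8-hydroxy-6-methoxy-3-(6-oxoundecyl)isochroman-1-one (target)
Conditions: BCl3 (2.5 equiv), CH2Cl2, −78 → 0 °C; then H2O
Reagents that add atoms: none
Why: Boron chelated between the C1 carbonyl oxygen and the peri C8 methoxy oxygen activates only that methyl ether for cleavage by chloride (chelation-controlled Lewis acid demethylation), so the C6 methyl ether, the ketone and C3 should stay intact.

Compound list
1 | hex-5-enal | C=CCCCC=O | starting material
2 | acetyl chloride | CC(=O)Cl | starting material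
3 | ketene | C=C=O | intermediate
4 | (R)-4-(pent-4-en-1-yl)oxetan-2-one | C=CCCC[C@@H]1CC(=O)O1 | intermediate
5 | 1-bromo-3,5-dimethoxybenzene | COc1cc(Br)cc(OC)c1 | starting material
6 | lithium enolate of 4, lithium (R)-4-(pent-4-en-1-yl)-4H-oxet-2-olate | C=CCCC[C@@H]1C=C([O-])O1.[Li+] | intermediate
7 | (2-bromo-4,6-dimethoxyphenyl)lithium | [Li]c1c(Br)cc(OC)cc1OC | intermediate
8 | 3,5-dimethoxybenzyne (1,2-didehydro-3,5-dimethoxybenzene) | COC1=CC(OC)=CC#C1 | intermediate
9 | (4R)-3-(2-lithio-3,5-dimethoxyphenyl)-4-(pent-4-en-1-yl)oxetan-2-one (C3 configuration transient, not defined) | C=CCCC[C@@H]1C(c2cc(OC)cc(OC)c2[Li])C(=O)O1 | intermediate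
10 | lithium alkoxide of the benzocyclobutene-fused oxetane (aryl C8a bonded to the former lactone carbonyl carbon; ring-fusion centres transient) | C=CCCC[C@@H]1C2c3cc(OC)cc(OC)c3C2([O-])O1.[Li+] | intermediate
11 | C4-lithiated (R)-6,8-dimethoxy-3-(pent-4-en-1-yl)isochroman-1-one (extended enolate, drawn as the C-lithio form) | C=CCCC[C@@H]1C([Li])c2cc(OC)cc(OC)c2C(=O)O1 | intermediate
12 | (R)-6,8-dimethoxy-3-(pent-4-en-1-yl)isochroman-1-one | C=CCCC[C@@H]1Cc2cc(OC)cc(OC)c2C(=O)O1 | intermediate
13 | oct-1-en-3-one | C=CC(=O)CCCCC | starting material
14 | (R)-6,8-dimethoxy-3-[(E)-6-oxoundec-4-en-1-yl]isochroman-1-one | CCCCCC(=O)/C=C/CCC[C@@H]1Cc2cc(OC)cc(OC)c2C(=O)O1 | intermediate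
15 | (R)-6,8-dimethoxy-3-(6-oxoundecyl)isochroman-1-one | CCCCCC(=O)CCCCC[C@@H]1Cc2cc(OC)cc(OC)c2C(=O)O1 | intermediate
16 | (R)-8-hydroxy-6-methoxy-3-(6-oxoundecyl)isochroman-1-one | CCCCCC(=O)CCCCC[C@@H]1Cc2cc(OC)cc(O)c2C(=O)O1 | target

Total step count: 4. Longest linear sequence: 4 steps (1 → 4 → 12 → 15 → 16).

Steps most likely to fail

1. Step 2 (proposed new method). What may go wrong:
- Proton transfer to aryllithium 9 before it reaches the carbonyl, which would stop at plain α-arylation of the lactone.
- Claisen-type self-condensation of enolate 6.
- Ring opening of anion 11 by β-elimination of the carboxylate.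

Fallback by known chemistry, setting out from 5 and returning at 12. Compound 5 is converted with magnesium in THF into (3,5-dimethoxyphenyl)magnesium bromide F1. Under CuI catalysis F1 opens commercial (S)-epichlorohydrin (ClC[C@@H]1CO1) at its epoxide CH2 to give (S)-1-chloro-3-(3,5-dimethoxyphenyl)propan-2-ol F2. Aqueous NaOH closes this to (S)-2-(3,5-dimethoxybenzyl)oxirane F3. Copper-catalysed opening with but-3-enylmagnesium bromide at the terminal carbon should give (R)-1-(3,5-dimethoxyphenyl)hept-6-en-2-ol F4. NBS in MeCN at 0 °C should brominate the ring position ortho to the side chain and para to a methoxy group, giving (R)-1-(2-bromo-3,5-dimethoxyphenyl)hept-6-en-2-ol F5. Palladium-catalysed carbonylative lactonisation (Pd(OAc)2, dppf, CO, Et3N, toluene, 100 °C) then closes the lactone to 12. In this fallback the stereocentre comes from epichlorohydrin and is never a reacting carbon.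

2. Step 1. What may go wrong:
- Insufficient or opposite facial selectivity in the ketene addition.
- Ketene dimerisation or aldehyde self-condensation outrunning the cycloaddition.

Fallback setting out from 1 and returning at 4. Roskamp homologation of 1 with ethyl diazoacetate and catalytic SnCl2 should give ethyl 3-oxooct-7-enoate F6. An (R)-selective ketoreductase with cofactor recycling reduces it to ethyl (R)-3-hydroxyoct-7-enoate F7 without touching the alkene. LiOH in THF/H2O gives (R)-3-hydroxyoct-7-enoic acid F8. Benzenesulfonyl chloride in pyridine at 0 °C lactonises F8 by carboxyl activation, with retention at the carbinol carbon, to 4.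

3. Step 4. What may go wrong:
- Poor site selectivity of ether cleavage, with loss of the C6 methyl ether as well.
- Incomplete cleavage at C8.

Fallback setting out from 15 and returning at 16. Exhaustive demethylation with excess BBr3 in CH2Cl2 gives (R)-6,8-dihydroxy-3-(6-oxoundecyl)isochroman-1-one F9. One equivalent of MeI with K2CO3 in acetone should then methylate only the C6 hydroxyl, because the C8 hydroxyl is held in a hydrogen bond to the lactone carbonyl.

Further compounds
F1 | step 2 | (3,5-dimethoxyphenyl)magnesium bromide | COc1cc(OC)cc([Mg]Br)c1
F2 | step 2 | (S)-1-chloro-3-(3,5-dimethoxyphenyl)propan-2-ol | ClC[C@@H](O)Cc1cc(OC)cc(OC)c1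
F3 | step 2 | (S)-2-(3,5-dimethoxybenzyl)oxirane | C1[C@@H](O1)Cc2cc(OC)cc(OC)c2
F4 | step 2 | (R)-1-(3,5-dimethoxyphenyl)hept-6-en-2-ol | C=CCCC[C@@H](O)Cc1cc(OC)cc(OC)c1
F5 | step 2 | (R)-1-(2-bromo-3,5-dimethoxyphenyl)hept-6-en-2-ol | C=CCCC[C@@H](O)Cc1cc(OC)cc(OC)c1Br
F6 | step 1 | ethyl 3-oxooct-7-enoate | C=CCCCC(=O)CC(=O)OCC
F7 | step 1 | ethyl (R)-3-hydroxyoct-7-enoate | C=CCCC[C@@H](O)CC(=O)OCC
F8 | step 1 | (R)-3-hydroxyoct-7-enoic acid | C=CCCC[C@@H](O)CC(=O)O
F9 | step 4 | (R)-6,8-dihydroxy-3-(6-oxoundecyl)isochroman-1-one | CCCCCC(=O)CCCCC[C@@H]1Cc2cc(O)cc(O)c2C(=O)O1
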